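Assumption: hericenone F (the target, 2S) is taken to arise in the fungus from achiral hericenone C by shift of the 2′,3′-olefin into conjugation with the 5′-ketone and 6-exo oxa-Michael closure by the 3-OH; compound numbers follow first appearance in the forward steps.

**Retrosynthetic overview**
1. Target 18 ⇐ hericenone C 16 (achiral, E/Z irrelevant): last-step catalytic asymmetric olefin transposition / 6-exo oxa-Michael (via dienone 17) closes the pyran and sets C2 (S).
2. 16 ⇐ allylphenol 12 + deconjugated phorone 15 by cross-metathesis.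
3. 12 ⇐ 5 by Vilsmeier formylation/chlorination, palmitate displacement and chelation-controlled mono-demethylation; 5 ⇐ 3,5-dimethoxybenzyl alcohol 1 + allyl bromide 2 by directed lithiation; 15 ⇐ phorone 13.
4. Ring order: the benzene ring is bought; the dihydropyran ring is the only ring formed, in the final step.

**Route**

Step 1
Reactants: 1 3,5-dimethoxybenzyl alcohol; 2 allyl bromide
Product: 5 (4-allyl-3,5-dimethoxyphenyl)methanol, via dilithiated benzyl alcohol 3 (not isolated), via lithium alkoxide of the product 4 (not isolated)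
Conditions: n-BuLi (2.3 equiv), TMEDA, THF–hexane, 0 °C → rt; CuBr·SMe2 (10 mol%), 2 (1.1 equiv), −78 → 0 °C; H2O
Reagents that add atoms: allyl bromide (compound 2), C=CCBr
Why: Directed ortho-metalation: the C4–H flanked by both methoxy groups is the most acidic ring position of the lithium alkoxide of 1, and the aryllithium is allylated by Cu-catalysed substitution of the symmetrical allyl bromide; no stereocenter.

Step 2
Reactants: 5 (4-allyl-3,5-dimethoxyphenyl)methanol
Product: 8 3-allyl-6-(chloromethyl)-2,4-dimethoxybenzaldehyde, via 4-allyl-3,5-dimethoxybenzyl chloride 6 (not isolated), via aryl iminium chloride 7 (not isolated)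
Conditions: POCl3 (3 equiv), DMF, 0 → 75 °C; ice-water
Reagents that add atoms: N,N-dimethylformamide, CN(C)C=O; phosphoryl chloride, O=P(Cl)(Cl)Cl; water, O
Why: Vilsmeier–Haack reaction: the chloroiminium reagent turns the benzylic alcohol into the chloride and formylates the only free ring position (C2 ≡ C6, ortho/para to the two OMe groups), with the isolated terminal alkene inert and hydrolysis delivering the aldehyde.

Step 3
Reactants: 8 3-allyl-6-(chloromethyl)-2,4-dimethoxybenzaldehyde; 9 sodium palmitate
Product: 10 (4-allyl-2-formyl-3,5-dimethoxyphenyl)methyl hexadecanoate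
Conditions: 9 (1.3 equiv), NaI (10 mol%), DMF, 60 °C
Reagents that add atoms: sodium palmitate (compound 9), CCCCCCCCCCCCCCCC(=O)[O-].[Na+]
Why: SN2 displacement of the benzylic chloride by carboxylate (iodide-assisted) installs the palmitate ester directly, without a free benzyl alcohol stage.

Step 4
Reactants: 10 (4-allyl-2-formyl-3,5-dimethoxyphenyl)methyl hexadecanoate
Product: 12 (4-allyl-2-formyl-3-hydroxy-5-methoxyphenyl)methyl hexadecanoate, via aryl dichloroborinate 11 (not isolated)
Conditions: BCl3 (1.2 equiv), CH2Cl2, −78 → 0 °C; H2O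
Reagents that add atoms: none
Why: Chelation-controlled Lewis-acid demethylation: BCl3 bridges the aldehyde oxygen and the ortho-methoxy oxygen, so only that ether is cleaved, while the para-OMe, the ester (its benzylic carbon deactivated by the ortho-CHO) and the allyl group survive at low temperature.

Step 5
Reactants: 13 phorone (2,6-dimethylhepta-2,5-dien-4-one)
Product: 15 2,6-dimethylhepta-1,5-dien-4-one, via lithium dienolate of phorone 14 (not isolated)
Conditions: LDA (1.05 equiv), THF, −78 °C; AcOH (inverse quench), −78 °C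
Reagents that add atoms: none
Why: Deconjugative protonation: phorone has only γ-hydrogens, so LDA gives the cross-conjugated dienolate, and kinetic protonation at the α-carbon gives the β,γ-unsaturated ketone.

Step 6
Reactants: 12 (4-allyl-2-formyl-3-hydroxy-5-methoxyphenyl)methyl hexadecanoate; 15 2,6-dimethylhepta-1,5-dien-4-one
Product: 16 hericenone C as 2′E/2′Z mixture, [2-formyl-3-hydroxy-5-methoxy-4-(3,7-dimethyl-5-oxoocta-2,6-dien-1-yl)phenyl]methyl hexadecanoate
Conditions: Hoveyda–Grubbs II (7.5 mol%), 15 (5 equiv), 1,4-benzoquinone (10 mol%), CH2Cl2, 40 °C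
Reagents that add atoms: 2,6-dimethylhepta-1,5-dien-4-one (compound 15), C=C(C)CC(=O)C=C(C)C
Why: Olefin cross-metathesis of a type-I allylarene with excess 1,1-disubstituted (type-III) alkene gives the trisubstituted olefin with loss of ethene, the electron-poor trisubstituted enone C=C being inert; the E/Z ratio does not matter because this double bond is moved in step 7.

Step 7
Reactants: 16 hericenone C (2′E/2′Z mixture)
Product: 18 (S)-hericenone F [(2S)-8-formyl-5-methoxy-2-methyl-2-(4-methyl-2-oxopent-3-en-1-yl)chroman-7-yl]methyl hexadecanoate, via conjugated dienone 17 (not isolated)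
Conditions: squaramide of 9-amino-9-deoxy-epi-quinine or -epi-quinidine and 3,5-bis(trifluoromethyl)aniline (10 mol%; pseudo-enantiomer chosen for the 2S chroman), toluene (0.05 M), 4 Å MS, 0 → 25 °C, 48 h
Reagents that add atoms: none
Why: Proposed new method: the catalyst's quinuclidine nitrogen (with the acidic ortho-formyl phenol as proton relay) removes a doubly activated C4′ proton and reprotonates at C2′ to give dienone 17 (3′E/3′Z, equilibrating through the dienolate), after which the squaramide-bound carbonyl and ammonium-bound phenoxide close the ring by 6-exo-trig oxa-Michael addition on the Si face of C3′ to set (2S); the closest known reactions are cinchona urea/squaramide-catalysed intramolecular oxa-Michael additions of phenols to enones giving 2-substituted chromans and amine-catalysed β,γ→α,β enone isomerisation, and the sense of induction is to be checked by chiral HPLC/CD.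

**Compound list**
1 | 3,5-dimethoxybenzyl alcohol | COc1cc(CO)cc(OC)c1 | starting material
2 | allyl bromide (3-bromoprop-1-ene) | C=CCBr | starting material
3 | lithium (4-lithio-3,5-dimethoxyphenyl)methanolate (not isolated) | [Li]OCc1cc(OC)c([Li])c(OC)c1 | intermediate
4 | lithium (4-allyl-3,5-dimethoxyphenyl)methanolate (not isolated) | [Li]OCc1cc(OC)c(CC=C)c(OC)c1 | intermediate
5 | (4-allyl-3,5-dimethoxyphenyl)methanol | OCc1cc(OC)c(CC=C)c(OC)c1 | intermediate
6 | 4-allyl-3,5-dimethoxybenzyl chloride (not isolated) | ClCc1cc(OC)c(CC=C)c(OC)c1 | intermediate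
7 | [3-allyl-6-(chloromethyl)-2,4-dimethoxybenzylidene]dimethyliminium chloride (not isolated) | C[N+](C)=Cc1c(CCl)cc(OC)c(CC=C)c1OC.[Cl-] | intermediate
8 | 3-allyl-6-(chloromethyl)-2,4-dimethoxybenzaldehyde | O=Cc1c(CCl)cc(OC)c(CC=C)c1OC | intermediate
9 | sodium palmitate (sodium hexadecanoate) | CCCCCCCCCCCCCCCC(=O)[O-].[Na+] | starting material
10 | (4-allyl-2-formyl-3,5-dimethoxyphenyl)methyl hexadecanoate | CCCCCCCCCCCCCCCC(=O)OCc1cc(OC)c(CC=C)c(OC)c1C=O | intermediate
11 | (4-allyl-3-dichloroboryloxy-2-formyl-5-methoxyphenyl)methyl hexadecanoate (not isolated) | CCCCCCCCCCCCCCCC(=O)OCc1cc(OC)c(CC=C)c(OB(Cl)Cl)c1C=O | intermediate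
12 | (4-allyl-2-formyl-3-hydroxy-5-methoxyphenyl)methyl hexadecanoate | CCCCCCCCCCCCCCCC(=O)OCc1cc(OC)c(CC=C)c(O)c1C=O | intermediate
13 | phorone (2,6-dimethylhepta-2,5-dien-4-one) | CC(C)=CC(=O)C=C(C)C | starting material
14 | lithium 2,6-dimethylhepta-1,3,5-trien-4-olate (not isolated) | [Li]OC(=CC(C)=C)C=C(C)C | intermediate
15 | 2,6-dimethylhepta-1,5-dien-4-one | C=C(C)CC(=O)C=C(C)C | intermediate
16 | hericenone C, 2′E/2′Z mixture: [2-formyl-3-hydroxy-5-methoxy-4-(3,7-dimethyl-5-oxoocta-2,6-dien-1-yl)phenyl]methyl hexadecanoate | CCCCCCCCCCCCCCCC(=O)OCc1cc(OC)c(CC=C(C)CC(=O)C=C(C)C)c(O)c1C=O | intermediate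
17 | conjugated dienone, 3′E/3′Z mixture: [2-formyl-3-hydroxy-5-methoxy-4-(3,7-dimethyl-5-oxoocta-3,6-dien-1-yl)phenyl]methyl hexadecanoate (not isolated) | CCCCCCCCCCCCCCCC(=O)OCc1cc(OC)c(CCC(C)=CC(=O)C=C(C)C)c(O)c1C=O | intermediate
18 | (S)-hericenone F, [(2S)-8-formyl-5-methoxy-2-methyl-2-(4-methyl-2-oxopent-3-en-1-yl)-3,4-dihydro-2H-chromen-7-yl]methyl hexadecanoate | CCCCCCCCCCCCCCCC(=O)OCc1cc(OC)c2c(c1C=O)O[C@](C)(CC(=O)C=C(C)C)CC2 | target

**Totals**
Total step count: 7. Longest linear sequence: 6 (steps 1, 2, 3, 4, 6, 7); step 5 is a one-step side branch.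

**Three steps most likely to fail, with fallbacks**

Step 7 (asymmetric isomerisation / oxa-Michael). The risks are slow olefin transposition, different facial outcomes from the 3′E and 3′Z forms of 17, and loss of ee by retro-oxa-Michael. The fallback sets out from 16 and comes back at 18. It replaces asymmetric catalysis by resolution with recycling: 16 is cyclised with an achiral base (Et3N or 10 mol% DBU, CH2Cl2, rt) to racemic hericenone F F1. Preparative chiral SFC on a polysaccharide carbamate phase then gives 18 and (R)-hericenone F F2. F2 is returned to F1 by warming with DBU (retro-oxa-Michael and re-closure) and resolved again.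

Step 6 (cross-metathesis to a trisubstituted olefin). The risks are homodimerisation of 12, allyl-to-propenyl isomerisation and low turnover with the type-III partner. The fallback sets out from 12 and 15 and comes back at 16. It makes the metathesis intramolecular through a temporary silicon tether. Luche reduction of 15 (NaBH4, CeCl3, MeOH, 0 °C) gives 2,6-dimethylhepta-1,5-dien-4-ol F3. F3 is treated with iPr2SiCl2/imidazole and then 12 to give the mixed diisopropylsilaketal F4. Ring-closing metathesis (Grubbs II, toluene, 80 °C, high dilution) gives the ten-membered cyclic silaketal F5. HF·pyridine releases 5′-hydroxy-5′-deoxohericenone C F6, and MnO2 oxidation of its allylic alcohol gives 16.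

Step 1 (regioselective dilithiation/allylation). The risk is competing lithiation at C2, between CH2OLi and OMe, or O-allylation. The fallback sets out from 1 and comes back at 12. It places the allyl group by aromatic Claisen rearrangement instead of metalation. Vilsmeier reaction of 1 (POCl3, DMF) gives 2-(chloromethyl)-4,6-dimethoxybenzaldehyde F7. Sodium palmitate in DMF gives (2-formyl-3,5-dimethoxyphenyl)methyl hexadecanoate F8. BCl3 gives (2-formyl-3-hydroxy-5-methoxyphenyl)methyl hexadecanoate F9. O-Allylation with 2 (K2CO3, acetone) gives [3-(allyloxy)-2-formyl-5-methoxyphenyl]methyl hexadecanoate F10. Heating F10 (N,N-diethylaniline, 190 °C) moves the allyl group to the only free ortho carbon and gives 12.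

**Further compounds**
F1 | step 7 | racemic hericenone F | CCCCCCCCCCCCCCCC(=O)OCc1cc(OC)c2c(c1C=O)OC(C)(CC(=O)C=C(C)C)CC2
F2 | step 7 | (R)-hericenone F | CCCCCCCCCCCCCCCC(=O)OCc1cc(OC)c2c(c1C=O)O[C@@](C)(CC(=O)C=C(C)C)CC2
F3 | step 6 | 2,6-dimethylhepta-1,5-dien-4-ol (racemic) | C=C(C)CC(O)C=C(C)C
F4 | step 6 | mixed diisopropylsilaketal of 12 (phenol oxygen) and F3 | CCCCCCCCCCCCCCCC(=O)OCc1cc(OC)c(CC=C)c(O[Si](C(C)C)(C(C)C)OC(CC(C)=C)C=C(C)C)c1C=O
F5 | step 6 | ten-membered cyclic diisopropylsilaketal with C2′=C3′ trisubstituted olefin | CCCCCCCCCCCCCCCC(=O)OCc1cc(OC)c2CC=C(C)CC(C=C(C)C)O[Si](C(C)C)(C(C)C)Oc2c1C=O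
F6 | step 6 | 5′-hydroxy-5′-deoxohericenone C, [2-formyl-3-hydroxy-4-(5-hydroxy-3,7-dimethylocta-2,6-dien-1-yl)-5-methoxyphenyl]methyl hexadecanoate | CCCCCCCCCCCCCCCC(=O)OCc1cc(OC)c(CC=C(C)CC(O)C=C(C)C)c(O)c1C=O
F7 | step 1 | 2-(chloromethyl)-4,6-dimethoxybenzaldehyde | O=Cc1c(CCl)cc(OC)cc1OC
F8 | step 1 | (2-formyl-3,5-dimethoxyphenyl)methyl hexadecanoate | CCCCCCCCCCCCCCCC(=O)OCc1cc(OC)cc(OC)c1C=O
F9 | step 1 | (2-formyl-3-hydroxy-5-methoxyphenyl)methyl hexadecanoate | CCCCCCCCCCCCCCCC(=O)OCc1cc(OC)cc(O)c1C=O
F10 | step 1 | [3-(allyloxy)-2-formyl-5-methoxyphenyl]methyl hexadecanoate | CCCCCCCCCCCCCCCC(=O)OCc1cc(OC)cc(OCC=C)c1C=O
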